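**Strategy.** The route rests on disconnecting the oxepane ether bond between the oxygen on C16 and the quaternary carbon C3 (asbestinin numbering), while adding a transannular C3–C7 bond that the target lacks. The key step exploits the 1,5-relationship, across the nine-membered oxonane, of the C7 ketone and the C3 ether carbon. Oxidative β-scission of a tertiary cyclopentanol fused to an 8-oxabicyclo[3.2.1]octane breaks C3–C7 and unveils oxonane and ketone. The C3 cation so formed is captured by the C16 silyl ether oxygen, closing the oxepane and setting C3. The compact tetracyclic precursor comes from an auxiliary-controlled Diels–Alder reaction, a stepwise [4+3] annulation and a samarium Barbier cyclisation.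

Key step: step 16

**Remarks.**
- Atom labels follow asbestinin numbering. C1 and C10 are the ring-fusion CH atoms of the cyclohexane (ring A). C2 (bonded to C1) and C9 (bonded to C10) carry the bridging tetrahydrofuran oxygen. C3 is the methyl-bearing quaternary ether carbon, C4–C6 and C8 are CH2, C7 is the ketone. C11 bears the acetate, C12 and C15 a methyl each, C14 carries the C15–C16 side chain, and C16 is the OCH2 carbon.
- Assumption on the chemistry: C3 is first made as an inconsequential mixture of epimers, because it is planarised in the key step. The SMILES of the intermediates that contain it before the key step therefore leave C3 (and C7 of the cyclopentanol) unassigned. The anomeric centre of the lactol and of its acetate is likewise of no consequence.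
- The menthyloxy butenolide is taken as a catalogue compound.

## Route

**Step 1**
Reactants: 1 benzyloxyacetyl chloride; 2 ethyl vinyl ether
Product: 4 (E)-1-(benzyloxy)-4-ethoxybut-3-en-2-one, via chloro ether adduct 3 (not isolated)
Conditions: neat (excess 2), 0 °C → rt; then Et3N, CH2Cl2, 0 °C
Reagents that add atoms: none
Why: Electrophilic acylation of the enol ether at its β-carbon gives the α-chloro ether, from which base removes HCl (E1cB) to give the (E)-β-alkoxy enone; adding the base only after C–C bond formation avoids ketene formation.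

**Step 2**
Reactants: 4 (E)-1-(benzyloxy)-4-ethoxybut-3-en-2-one
Product: 5 (1E,3Z)-4-(benzyloxy)-3-(tert-butyldimethylsilyloxy)-1-ethoxybuta-1,3-diene
Conditions: TBSOTf, Et3N, Et2O, 0 °C
Reagents that add atoms: tert-butyldimethylsilyl trifluoromethanesulfonate CC(C)(C)[Si](C)(C)OS(=O)(=O)C(F)(F)F
Why: Soft enolisation (silyl triflate/amine) of the α-alkoxy ketone gives the silyl dienol ether, the (Z)-enol ether (OBn cis to OSi) being favoured, which places OBn on the outside of the 1-alkoxy-3-silyloxy diene.

**Step 3**
Reactants: 5 (1E,3Z)-4-(benzyloxy)-3-(tert-butyldimethylsilyloxy)-1-ethoxybuta-1,3-diene; 6 (5R)-5-(l-menthyloxy)furan-2(5H)-one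
Product: 8 bicyclic enone lactone, via cycloadduct silyl enol ether 7 (not isolated)
Conditions: toluene, 110 °C (sealed tube); then 1 M HCl, THF, 0 °C
Reagents that add atoms: none
Why: Thermal normal-demand Diels–Alder reaction followed by acid hydrolysis/β-elimination: the diene adds anti to the menthyloxy group (sets C1 and C10, cis), its silyloxy-activated C11 terminus bonds to the lactone β-carbon C10, the endo transition state places 11-OBn cis to the lactone ring (sets C11), and acid then unmasks the C12 ketone and expels ethanol to give the C13=C14 enone.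

**Step 4**
Reactants: 8 bicyclic enone lactone
Product: 10 dienyl triflate, via magnesium enolate 9 (not isolated)
Conditions: isopropenylmagnesium bromide, CuBr·SMe2 (20 mol%), THF, −78 °C; then N-(5-chloropyridin-2-yl)bis(trifluoromethanesulfonimide), −78 → 0 °C
Reagents that add atoms: isopropenylmagnesium bromide CC(=C)[Mg]Br; N-(5-chloropyridin-2-yl)bis(trifluoromethanesulfonimide) FC(F)(F)S(=O)(=O)N(c1ccc(Cl)cn1)S(=O)(=O)C(F)(F)F
Why: Copper-catalysed conjugate addition takes place on the convex face anti to the C1–C2 bond of the cis-fused bicycle (sets C14, trans to the C1 substituent), and the regiodefined enolate is trapped on oxygen as the enol triflate.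

**Step 5**
Reactants: 10 dienyl triflate
Product: 11 methyl diene lactone
Conditions: Me2Zn, Pd(PPh3)4 (5 mol%), THF, 0 → 40 °C
Reagents that add atoms: dimethylzinc C[Zn]C
Why: Negishi cross-coupling of the alkenyl triflate installs the C12 methyl group; lactone, acetal, benzyl ether and the second alkene are inert.

**Step 6**
Reactants: 11 methyl diene lactone
Product: 13 primary alcohol with ring alkene, via B-alkyl-9-BBN adduct 12 (not isolated)
Conditions: 9-BBN, THF, 0 °C → rt; then NaBO3·4H2O, H2O, rt
Reagents that add atoms: sodium perborate (NaBO3·4H2O) [Na+].[O-]OB=O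
Why: Anti-Markovnikov hydroboration–oxidation of the 1,1-disubstituted alkene (9-BBN leaves the trisubstituted ring alkene); in the reactive rotamer H14 eclipses C15=C16 and the borane adds anti to the branched C1 flank (allylic-strain model), which sets C15.

**Step 7**
Reactants: 13 primary alcohol with ring alkene
Product: 15 diol lactone, via saturated benzyl ether 14 (not isolated)
Conditions: H2 (1 atm), [Ir(cod)(PCy3)(py)]PF6 (5 mol%), CH2Cl2, rt; then Pd/C (10% palladium on carbon), MeOH, H2 (1 atm), rt
Reagents that add atoms: none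
Why: Hydroxyl-directed homogeneous hydrogenation followed by hydrogenolysis: the cationic iridium centre bound to the C16 hydroxyl, which hangs from the top face at C14, delivers H2 to that face of C12=C13 and so sets C12 (methyl cis to the C11 oxygen), after which palladium removes the benzyl group.

**Step 8**
Reactants: 15 diol lactone
Product: 16 silyl ether hydroxy lactone
Conditions: TBSCl, imidazole, CH2Cl2, 0 °C
Reagents that add atoms: tert-butyldimethylsilyl chloride CC(C)(C)[Si](C)(C)Cl
Why: Silylation (silyl ether formation) is selective for the primary hydroxyl over the hindered secondary C11 hydroxyl.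

**Step 9**
Reactants: 16 silyl ether hydroxy lactone
Product: 18 diacetate (lactol acetate), via lactol 17 (not isolated)
Conditions: iBu2AlH (2.2 equiv), CH2Cl2, −78 °C; then pyridine, DMAP, Ac2O, −78 → 0 °C
Reagents that add atoms: acetic anhydride CC(=O)OC(C)=O
Why: Reductive acetylation: iBu2AlH stops at the aluminium lactolate at −78 °C, which is acetylated in situ together with the C11 alkoxide, so that C2 reaches the aldehyde oxidation level with the better leaving group while the menthyl acetal and the silyl ether are untouched.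

**Step 10**
Reactants: 19 6-chlorohexan-2-one
Product: 20 6-chloro-3-methylidenehexan-2-one
Conditions: (CH2O)n, N-methylanilinium trifluoroacetate, THF, reflux
Reagents that add atoms: paraformaldehyde (as formaldehyde) C=O
Why: Mannich-type α-methylenation (amine-salt catalysed aldol condensation with formaldehyde and elimination) at the more substituted α-carbon of the methyl ketone.

**Step 11**
Reactants: 20 6-chloro-3-methylidenehexan-2-one
Product: 21 (E)-[(6-chloro-3-methylhex-2-en-2-yl)oxy]triethylsilane
Conditions: Et3SiH, RhCl(PPh3)3 (1 mol%), THF, 50 °C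
Reagents that add atoms: triethylsilane CC[SiH](CC)CC
Why: Rhodium-catalysed 1,4-hydrosilylation of the enone delivers the tetrasubstituted silyl enol ether regiospecifically, which direct enolisation of the ketone could not guarantee; the alkyl chloride is inert.

**Step 12**
Reactants: 18 diacetate (lactol acetate); 21 (E)-[(6-chloro-3-methylhex-2-en-2-yl)oxy]triethylsilane
Product: 22 C-glycoside methyl ketone
Conditions: Et3SiOTf (20 mol%), CH2Cl2, −78 °C
Reagents that add atoms: none
Why: Mukaiyama-type addition to the cyclic oxocarbenium ion formed by selective ionisation of the anomeric acetate at −78 °C: the enol silane attacks the convex face, anti to the C1–C14 bond (sets C2), and creates the quaternary C3 as an inconsequential epimer mixture.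

**Step 13**
Reactants: 22 C-glycoside methyl ketone
Product: 23 tricyclic chloro ketone
Conditions: TMSOTf (2.5 equiv), iPr2NEt, CH2Cl2, −78 → −30 °C
Reagents that add atoms: none
Why: Ionisation of the menthyl acetal and intramolecular Mukaiyama-type attack of the methyl-ketone enol silane (formed in situ at C8, the only enolisable site) on the C9 oxocarbenium ion, the ring-closing half of a [4+3] annulation: the tether reaches only the face that carries C3, which sets C9 and closes the six-membered ring of the 8-oxabicyclo[3.2.1]octanone.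

**Step 14**
Reactants: 23 tricyclic chloro ketone
Product: 24 tricyclic iodo ketone
Conditions: NaI, acetone, reflux
Reagents that add atoms: sodium iodide [Na+].[I-]
Why: Finkelstein halide exchange (SN2) at the primary chloride prepares the precursor for the samarium step.

**Step 15**
Reactants: 24 tricyclic iodo ketone
Product: 25 tetracyclic tertiary cyclopentanol
Conditions: SmI2, HMPA, THF, −78 → 0 °C
Reagents that add atoms: none
Why: Samarium Barbier cyclisation: reduction of the primary iodide and 5-exo addition to the adjacent ketone gives the cis-fused tertiary cyclopentanol (C6–C7 bond), acetate and silyl ether being inert to SmI2.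

**Step 16**
Reactants: 25 tetracyclic tertiary cyclopentanol
Product: 27 target CNP0288436.2, via tertiary iodide 26 (not isolated)
Conditions: PhI(OAc)2, I2, CH2Cl2, visible light, 25 °C
Reagents that add atoms: none
Why: Proposed new method: the tertiary hypoiodite formed from 25 and AcOI is photolysed to the C7 alkoxy radical, whose β-scission cleaves the ring-fusion bond C3–C7 to give the C7 ketone and the tertiary C3 radical; iodine transfer gives iodide 26, which ionises (assisted by I2 and PhI(OAc)2) to the C3 cation that is captured by the C16 silyl ether oxygen with loss of the silyl group to acetate, PhI(OAc)2 being the net oxidant. The closest known reaction type is the PhI(OAc)2/I2 hypoiodite β-fragmentation of ring-fusion tertiary alcohols to medium-ring ketones, with its oxidative trapping of the carbon radical by an internal oxygen nucleophile. The oxonane is not closed by a new bond but released from the bicycle by fragmentation (ring expansion), and the oxepane is closed by 7-exo capture of the cation (SN1) through the O–C3 bond. The only new stereocentre, C3, is controlled by the ring system: the oxonane holds C4 beneath the tetrahydrofuran ring, so the oxygen tethered from C14 on the opposite flank reaches only one face of the planar C3, and reversible ionisation makes this least-strained epimer the thermodynamic one as well. The step needs scission towards C3 and not C6 or C8, secured by the tertiary radical and the strain relief of two rings (minor C7–C6 scission returns iodide 24, which can be recycled), and a single free hydroxyl, secured by the silyl cap on the C16 oxygen. Capture must also outrun hydride shift from C2 and proton loss; the C2–H bond lies near the nodal plane of the ring-constrained cation.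

## Compound list

1 | benzyloxyacetyl chloride | O=C(Cl)COCc1ccccc1 | starting material
2 | ethyl vinyl ether | C=COCC | starting material
3 | 1-(benzyloxy)-4-chloro-4-ethoxybutan-2-one (chloro ether adduct) | CCOC(Cl)CC(=O)COCc1ccccc1 | intermediate
4 | (E)-1-(benzyloxy)-4-ethoxybut-3-en-2-one | CCO/C=C/C(=O)COCc1ccccc1 | intermediate
5 | (1E,3Z)-4-(benzyloxy)-3-(tert-butyldimethylsilyloxy)-1-ethoxybuta-1,3-diene | CCO/C=C/C(O[Si](C)(C)C(C)(C)C)=C/OCc1ccccc1 | intermediate
6 | (5R)-5-(l-menthyloxy)furan-2(5H)-one | CC(C)[C@@H]1CC[C@@H](C)C[C@H]1O[C@H]1C=CC(=O)O1 | starting material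
7 | cycloadduct silyl enol ether: cis-fused lactone (C2=O) with menthyl acetal at C9, C12(OTBS)=C13, 14-OEt and 11-OBn cis to the lactone ring, ring A anti to O-menthyl | c1ccccc1CO[C@H]1[C@@H]([C@H](O[C@@H]3C[C@H](C)CC[C@H]3C(C)C)OC2=O)[C@@H]2[C@@H](OCC)C=C1O[Si](C)(C)C(C)(C)C | intermediate
8 | bicyclic enone lactone: C12 ketone, C13=C14, 11-OBn cis to C10–C9, cis fusion at C1/C10, 9-O-menthyl trans to C10–C11 | c1ccccc1CO[C@H]1[C@@H]([C@H](O[C@@H]3C[C@H](C)CC[C@H]3C(C)C)OC2=O)[C@@H]2C=CC1=O | intermediate
9 | bromomagnesium enolate (C12–O, C12=C13) with 14-isopropenyl trans to C1–C2 | c1ccccc1CO[C@H]1[C@@H]([C@H](O[C@@H]3C[C@H](C)CC[C@H]3C(C)C)OC2=O)[C@@H]2[C@H](C(C)=C)C=C1O[Mg]Br | intermediate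
10 | dienyl triflate (12-OTf, C12=C13, 14-isopropenyl) | c1ccccc1CO[C@H]1[C@@H]([C@H](O[C@@H]3C[C@H](C)CC[C@H]3C(C)C)OC2=O)[C@@H]2[C@H](C(C)=C)C=C1OS(=O)(=O)C(F)(F)F | intermediate
11 | methyl diene lactone (12-CH3, C12=C13, 14-isopropenyl) | c1ccccc1CO[C@H]1[C@@H]([C@H](O[C@@H]3C[C@H](C)CC[C@H]3C(C)C)OC2=O)[C@@H]2[C@H](C(C)=C)C=C1C | intermediate
12 | B-alkyl-9-borabicyclo[3.3.1]nonane adduct at C16 | c1ccccc1CO[C@H]1[C@@H]([C@H](O[C@@H]3C[C@H](C)CC[C@H]3C(C)C)OC2=O)[C@@H]2[C@H]([C@@H](C)CB4C5CCCC4CCC5)C=C1C | intermediate
13 | primary alcohol with ring alkene (C15 stereocentre, C16–OH, C12=C13) | c1ccccc1CO[C@H]1[C@@H]([C@H](O[C@@H]3C[C@H](C)CC[C@H]3C(C)C)OC2=O)[C@@H]2[C@H]([C@@H](C)CO)C=C1C | intermediate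
14 | saturated benzyl ether (12-CH3 cis to the C11 oxygen) | c1ccccc1CO[C@H]1[C@@H]([C@H](O[C@@H]3C[C@H](C)CC[C@H]3C(C)C)OC2=O)[C@@H]2[C@H]([C@@H](C)CO)C[C@H]1C | intermediate
15 | diol lactone (11-OH, 16-OH) | O[C@H]1[C@@H]([C@H](O[C@@H]3C[C@H](C)CC[C@H]3C(C)C)OC2=O)[C@@H]2[C@H]([C@@H](C)CO)C[C@H]1C | intermediate
16 | silyl ether hydroxy lactone (16-OTBS, 11-OH) | O[C@H]1[C@@H]([C@H](O[C@@H]3C[C@H](C)CC[C@H]3C(C)C)OC2=O)[C@@H]2[C@H]([C@@H](C)CO[Si](C)(C)C(C)(C)C)C[C@H]1C | intermediate
17 | lactol (C2–OH; aluminium lactolate in the flask; either anomer) | O[C@H]1[C@@H]([C@H](O[C@@H]3C[C@H](C)CC[C@H]3C(C)C)OC2O)[C@@H]2[C@H]([C@@H](C)CO[Si](C)(C)C(C)(C)C)C[C@H]1C | intermediate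
18 | diacetate: 2-acetoxy-9-(l-menthyloxy) bis-acetal with 11-OAc (drawn as the anomer with 2-OAc trans to C1–C14) | CC(=O)O[C@H]1[C@@H]([C@H](O[C@@H]3C[C@H](C)CC[C@H]3C(C)C)O[C@@H]2OC(C)=O)[C@@H]2[C@H]([C@@H](C)CO[Si](C)(C)C(C)(C)C)C[C@H]1C | intermediate
19 | 6-chlorohexan-2-one | CC(=O)CCCCCl | starting material
20 | 6-chloro-3-methylidenehexan-2-one | CC(=O)C(=C)CCCCl | intermediate
21 | (E)-[(6-chloro-3-methylhex-2-en-2-yl)oxy]triethylsilane | C/C(O[Si](CC)(CC)CC)=C(/C)CCCCl | intermediate
22 | C-glycoside methyl ketone: C2 bonded, trans to C1–C14, to quaternary C3 carrying CH3, (CH2)3Cl and acetyl; C3 epimers | CC(=O)O[C@H]1[C@@H]([C@H](O[C@@H]3C[C@H](C)CC[C@H]3C(C)C)O[C@@H]2C(C)(CCCCl)C(C)=O)[C@@H]2[C@H]([C@@H](C)CO[Si](C)(C)C(C)(C)C)C[C@H]1C | intermediate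
23 | tricyclic chloro ketone: 8-oxabicyclo[3.2.1]octan-3-one (C7 ketone) exo-fused to ring A, C3 with CH3 and (CH2)3Cl; C3 epimers | CC(=O)O[C@H]1[C@@H]([C@@H]2CC(=O)C(C)(CCCCl)[C@H]3O2)[C@@H]3[C@H]([C@@H](C)CO[Si](C)(C)C(C)(C)C)C[C@H]1C | intermediate
24 | tricyclic iodo ketone; C3 epimers | CC(=O)O[C@H]1[C@@H]([C@@H]2CC(=O)C(C)(CCCI)[C@H]3O2)[C@@H]3[C@H]([C@@H](C)CO[Si](C)(C)C(C)(C)C)C[C@H]1C | intermediate
25 | tetracyclic tertiary cyclopentanol (C3–C7 bond, 7-OH, 3-CH3, cis-fused; C3/C7 epimer pair) | CC(=O)O[C@H]1[C@@H]([C@@H]2CC4(O)CCCC4(C)[C@H]3O2)[C@@H]3[C@H]([C@@H](C)CO[Si](C)(C)C(C)(C)C)C[C@H]1C | intermediate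
26 | tertiary iodide: oxonan-7-one with C3(CH3)I and 16-OTBS | CC(=O)O[C@H]1[C@@H]([C@@H]2CC(=O)CCCC(C)(I)[C@H]3O2)[C@@H]3[C@H]([C@@H](C)CO[Si](C)(C)C(C)(C)C)C[C@H]1C | intermediate
27 | target CNP0288436.2 (11-acetoxy-7-oxo tetracycle with oxepane and oxonane) | CC(=O)O[C@H]1[C@@H]2[C@@H]3[C@@H](C[C@H]1C)[C@@H](C)CO[C@@]1(C)CCCC(=O)C[C@@H]2O[C@@H]31 | target

## Step count and risks

Total step count: 16. Longest linear sequence: 14 steps (steps 1–9 and 12–16; steps 10 and 11 make the side fragment).

**Steps most likely to fail**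

1. **Step 16** (Proposed new method).
   - What may go wrong: after β-scission the C3 cation may lose a proton, or take a hydride from C2, faster than the seven-membered capture by the weakly nucleophilic silyl ether oxygen; part of the alkoxy radical may also cleave towards C6.
   - Fallback (sets out from 25, returns at 27): the fragmentation and the etherification are separated with known reactions. Pb(OAc)4 with catalytic Cu(OAc)2 (pyridine, benzene, 80 °C) effects the same β-scission but ends in oxidative elimination to the 3-methylidene oxonanone silyl ether F1. Bu4NF/AcOH then frees the primary alcohol F2. N-Iodosuccinimide (CH2Cl2, 0 °C) closes the oxepane by Markovnikov 7-exo iodoetherification to the iodomethyl oxepane ether F3, which forms the same O–C3 bond under the same facial constraint. Bu3SnH/AIBN (benzene, 80 °C) removes iodine to give 27. Endocyclic olefin isomers of F1 should converge on 27 in the same way.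

2. **Step 12.**
   - What may go wrong: slow addition of the hindered tetrasubstituted enol silane, so that ionisation of the menthyl acetal with attack at C9, or loss of the silyl ether, competes.
   - Fallback (sets out from 18, returns at 24): the quaternary carbon is built from a doubly activated, regiochemically unambiguous donor. The trimethylsilyl enol ether of allyl 2-methylacetoacetate (Et3SiOTf, CH2Cl2, −78 °C) should give the C-glycoside keto allyl ester F4. TMSOTf/iPr2NEt closes the oxabicycle to the bicyclic β-keto allyl ester F5. Pd(PPh3)4 (THF, rt) effects decarboxylative allylation to the allyl methyl ketone F6. 9-BBN then NaBO3·4H2O gives the primary alcohol F7, and I2/PPh3/imidazole converts it into 24. F4–F7 are C3-epimer mixtures like their counterparts in the main route.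

3. **Step 6.**
   - What may go wrong: poor facial selectivity in the hydroboration of the isopropenyl group, giving a mixture at C15.
   - Fallback (sets out from 8, returns at 13): C15 is set by catalyst control instead. The copper-catalysed addition/triflation of step 4, run with [3-(tert-butyldimethylsilyloxy)prop-1-en-2-yl]magnesium bromide, gives the silyloxymethyl dienyl triflate F8. Me2Zn/Pd(PPh3)4 gives the methyl diene silyl ether F9, and Bu4NF the 2-substituted allylic alcohol F10. Hydrogenation with Ru(OAc)2(BINAP) (H2, MeOH; the ligand antipode matched to C14 is used) reduces only the allylic-alcohol alkene and sets C15, giving 13.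

## Further compounds

F1 | step 16 | 3-methylidene oxonanone silyl ether (C3=CH2, C7 ketone, 16-OTBS) | CC(=O)O[C@H]1[C@@H]([C@@H]2CC(=O)CCCC(=C)[C@H]3O2)[C@@H]3[C@H]([C@@H](C)CO[Si](C)(C)C(C)(C)C)C[C@H]1C
F2 | step 16 | 3-methylidene oxonanone primary alcohol | CC(=O)O[C@H]1[C@@H]([C@@H]2CC(=O)CCCC(=C)[C@H]3O2)[C@@H]3[C@H]([C@@H](C)CO)C[C@H]1C
F3 | step 16 | iodomethyl oxepane ether (target with CH2I in place of the C3 methyl) | CC(=O)O[C@H]1[C@@H]2[C@@H]3[C@@H](C[C@H]1C)[C@@H](C)CO[C@@]1(CI)CCCC(=O)C[C@@H]2O[C@@H]31
F4 | step 12 | C-glycoside keto allyl ester (C3 with CH3, CO2allyl and acetyl) | CC(=O)O[C@H]1[C@@H]([C@H](O[C@@H]3C[C@H](C)CC[C@H]3C(C)C)O[C@@H]2C(C)(C(=O)OCC=C)C(C)=O)[C@@H]2[C@H]([C@@H](C)CO[Si](C)(C)C(C)(C)C)C[C@H]1C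
F5 | step 12 | bicyclic β-keto allyl ester (8-oxabicyclo[3.2.1]octan-3-one with C3 CH3 and CO2allyl) | CC(=O)O[C@H]1[C@@H]([C@@H]2CC(=O)C(C)(C(=O)OCC=C)[C@H]3O2)[C@@H]3[C@H]([C@@H](C)CO[Si](C)(C)C(C)(C)C)C[C@H]1C
F6 | step 12 | allyl methyl ketone (C3 with CH3 and allyl) | CC(=O)O[C@H]1[C@@H]([C@@H]2CC(=O)C(C)(CC=C)[C@H]3O2)[C@@H]3[C@H]([C@@H](C)CO[Si](C)(C)C(C)(C)C)C[C@H]1C
F7 | step 12 | primary alcohol (C3 with CH3 and 3-hydroxypropyl) | CC(=O)O[C@H]1[C@@H]([C@@H]2CC(=O)C(C)(CCCO)[C@H]3O2)[C@@H]3[C@H]([C@@H](C)CO[Si](C)(C)C(C)(C)C)C[C@H]1C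
F8 | step 6 | silyloxymethyl dienyl triflate (14-[3-(TBSO)prop-1-en-2-yl], 12-OTf) | c1ccccc1CO[C@H]1[C@@H]([C@H](O[C@@H]3C[C@H](C)CC[C@H]3C(C)C)OC2=O)[C@@H]2[C@H](C(=C)CO[Si](C)(C)C(C)(C)C)C=C1OS(=O)(=O)C(F)(F)F
F9 | step 6 | methyl diene silyl ether | c1ccccc1CO[C@H]1[C@@H]([C@H](O[C@@H]3C[C@H](C)CC[C@H]3C(C)C)OC2=O)[C@@H]2[C@H](C(=C)CO[Si](C)(C)C(C)(C)C)C=C1C
F10 | step 6 | 2-substituted allylic alcohol | c1ccccc1CO[C@H]1[C@@H]([C@H](O[C@@H]3C[C@H](C)CC[C@H]3C(C)C)OC2=O)[C@@H]2[C@H](C(=C)CO)C=C1C
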